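Zeylenone is cut at C2–C3 of its cyclohexenone ring. C3, the benzoyloxy-bearing carbon, is the γ-position of the C6 ketone across C4=C5, and C2 is a latent aldehyde on the fully substituted C1, so an acyclic keto aldehyde has a single enolisable site. A magnesium-chelated intramolecular vinylogous aldol addition closes the six-membered ring and sets C2 and C3 in one operation under control of C1, with both benzoates already in place. The precursor is built from L-erythrulose, whose C1–C3 become C7, C1 and C2; its stereocentre directs formation of C1 and is then erased by glycol cleavage.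

Key step: step 7

Numbering used below (target ring): C1 = quaternary carbinol carbon bearing OH and C7H2OBz; C2 = CH(OH); C3 = CH(OBz); C4=C5 = alkene; C6 = ketone.

Assumption: L-erythrulose is bought as its hydrate and dried in the flask by the excess 2,2-dimethoxypropane; methoxyallene, allyl benzoate and dimethylboron bromide are purchased.

Step 1
Reactants: 1 L-erythrulose
Product: 2 1-[(4S)-2,2-dimethyl-1,3-dioxolan-4-yl]-2-hydroxyethan-1-one (3,4-O-isopropylidene-L-erythrulose)
Conditions: Me2C(OMe)2, acetone, TsOH·H2O (cat.), rt; Et3N quench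
Reagents that add atoms: 2,2-dimethoxypropane, COC(C)(C)OC
Why: Acid-catalysed transketalisation closes the five-membered dioxolane on the terminal 3,4-diol in preference to a six-membered ring through the ketone, and the existing stereocentre is not touched.

Step 2
Reactants: 2 3,4-O-isopropylidene-L-erythrulose
Product: 3 2-[(4S)-2,2-dimethyl-1,3-dioxolan-4-yl]-2-oxoethyl benzoate
Conditions: BzCl, pyridine, CH2Cl2, 0 °C
Reagents that add atoms: benzoyl chloride, O=C(Cl)c1ccccc1
Why: Pyridine-mediated O-acylation of the only free hydroxyl installs the future C7 benzoate at low temperature, where the α-stereocentre of the ketone should not epimerise.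

Step 3
Reactants: 3 2-[(4S)-2,2-dimethyl-1,3-dioxolan-4-yl]-2-oxoethyl benzoate; 4 methoxyallene
Product: 7 (2S)-2-[(4S)-2,2-dimethyl-1,3-dioxolan-4-yl]-3-methoxy-2-(methoxymethoxy)penta-3,4-dien-1-yl benzoate, via 1-lithio-1-methoxyallene 5 (not isolated), via lithium alkoxide 6 (not isolated)
Conditions: 4 (1.3 equiv), n-BuLi (1.2 equiv), THF, −78 °C; add 3, −78 °C; then MeOCH2Cl, DMPU, −78 to −20 °C
Reagents that add atoms: chloromethyl methyl ether, COCCl
Why: 1,2-Addition of lithiated methoxyallene (an acryloyl anion equivalent) to the strongly activated α,α'-dioxygenated ketone should outrun attack on the aryl ester at −78 °C and follow the polar Felkin–Anh model (dioxolane C–O bond anti to the nucleophile) to give the anti adduct with the new quaternary centre S, and the alkoxide is capped by Williamson-type O-alkylation as the chelating MOM ether before the neighbouring benzoate can shift.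

Step 4
Reactants: 7 (2S)-2-[(4S)-2,2-dimethyl-1,3-dioxolan-4-yl]-3-methoxy-2-(methoxymethoxy)penta-3,4-dien-1-yl benzoate
Product: 8 (2S)-2-[(4S)-2,2-dimethyl-1,3-dioxolan-4-yl]-2-(methoxymethoxy)-3-oxopent-4-en-1-yl benzoate
Conditions: 0.5 M aq. H2SO4, THF, 0 °C
Reagents that add atoms: water, O
Why: Mild acid hydrolysis of the allenyl enol ether (protonation at the central allene carbon, then loss of methanol from the hemiketal) unmasks the vinyl ketone much faster than the acetonide or the MOM acetal is cleaved.

Step 5
Reactants: 8 (2S)-2-[(4S)-2,2-dimethyl-1,3-dioxolan-4-yl]-2-(methoxymethoxy)-3-oxopent-4-en-1-yl benzoate; 9 allyl benzoate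
Product: 10 (2E,5S)-5-[(4S)-2,2-dimethyl-1,3-dioxolan-4-yl]-5-(methoxymethoxy)-4-oxohex-2-ene-1,6-diyl dibenzoate
Conditions: 9 (3 equiv), second-generation Hoveyda–Grubbs catalyst RuCl2(H2IMes)(=CH-C6H4-2-OiPr) (5 mol %), CH2Cl2, 40 °C
Reagents that add atoms: none
Why: Olefin cross-metathesis between the hindered, electron-poor vinyl ketone (which does not dimerise) and an excess of the readily dimerising allyl ester should be selective for the cross product and give the E-enone, driven by loss of ethylene.

Step 6
Reactants: 10 (2E,5S)-5-[(4S)-2,2-dimethyl-1,3-dioxolan-4-yl]-5-(methoxymethoxy)-4-oxohex-2-ene-1,6-diyl dibenzoate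
Product: 11 (2E,5S)-5-formyl-5-(methoxymethoxy)-4-oxohex-2-ene-1,6-diyl dibenzoate
Conditions: H5IO6 (2 equiv), EtOAc, 0 °C to rt; used crude
Reagents that add atoms: none
Why: Periodic acid in ethyl acetate hydrolyses the terminal acetonide and cleaves the liberated 1,2-diol in the same flask (Malaprade glycol cleavage), so the former erythrulose stereocentre becomes the C2 aldehyde while the MOM ether protects C1 from over-cleavage.

Step 7
Reactants: 11 (2E,5S)-5-formyl-5-(methoxymethoxy)-4-oxohex-2-ene-1,6-diyl dibenzoate
Product: 14 [(1S,5R,6S)-5-(benzoyloxy)-6-hydroxy-1-(methoxymethoxy)-2-oxocyclohex-3-en-1-yl]methyl benzoate, via bromomagnesium dienolate 12 (not isolated), via trimethylsilyl ether 13 (not isolated)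
Conditions: MgBr2·OEt2 (3 equiv), Et3N (4 equiv), Me3SiCl (3 equiv), CH2Cl2 (0.01 M), 0 °C to rt; then 1 M HCl/THF, 0 °C
Reagents that add atoms: none
Why: Magnesium bromide binds the ketone and triethylamine removes a C3 proton (the only acidic C–H in 11, since C1 carries no hydrogen and the aldehyde cannot enolise), giving the bromomagnesium dienolate 12, whose γ-carbon C3 adds to the magnesium-activated C2 aldehyde; chlorotrimethylsilane then traps the aldolate as 13, which blocks retro-aldol and 1,2-benzoyl shift, and the acidic work-up frees the C2 hydroxyl. The closest known reaction types are the magnesium halide/amine soft-enolisation direct aldol addition and the intramolecular vinylogous aldol cyclisation of γ-enolisable enones. The cyclohexenone ring closes in the 6-(enolendo)-exo-trig mode, and the competing α-attack through C5 is excluded because it would give a cyclobutane. C2 is controlled by a five-membered Cram chelate of magnesium between the aldehyde oxygen and the MOM-bearing O1: with the nucleophile forced to arrive from the side of the C6 tether, the new C2–O bond ends equatorial and cis to the axial C1–O bond while the CH2OBz group stays equatorial. C3 is controlled by the dienolate geometry in a chair-like transition state: only the dienolate with C1 and C4 cis on C5=C6 and the benzoate on the outside (E) of C3=C4 can reach the aldehyde, which places the benzoate equatorial and trans to the C2 oxygen. The step needs γ-regioselectivity, one reactive dienolate geometry and chelate-controlled facial selectivity, secured respectively by ring size, by reversible enolisation under the amine/ammonium buffer and by the chelating MOM ether on C1 together with excess MgBr2.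

Step 8
Reactants: 14 [(1S,5R,6S)-5-(benzoyloxy)-6-hydroxy-1-(methoxymethoxy)-2-oxocyclohex-3-en-1-yl]methyl benzoate
Product: 15 zeylenone, [(1S,5R,6S)-5-(benzoyloxy)-1,6-dihydroxy-2-oxocyclohex-3-en-1-yl]methyl benzoate
Conditions: Me2BBr (4 equiv), CH2Cl2, −78 °C; then THF/sat. aq. NaHCO3, 0 °C
Reagents that add atoms: none
Why: Dimethylboron bromide cleaves the MOM acetal at −78 °C by Lewis acid-assisted acetal exchange (through the bromomethyl ether, hydrolysed on work-up) and should leave the two benzoates, the enone and the three stereocentres untouched.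

Compound list
1 | L-erythrulose, (3S)-1,3,4-trihydroxybutan-2-one | OCC(=O)[C@@H](O)CO | starting material
2 | 1-[(4S)-2,2-dimethyl-1,3-dioxolan-4-yl]-2-hydroxyethan-1-one | OCC(=O)[C@@H]1COC(C)(C)O1 | intermediate
3 | 2-[(4S)-2,2-dimethyl-1,3-dioxolan-4-yl]-2-oxoethyl benzoate | O=C(OCC(=O)[C@@H]1COC(C)(C)O1)c1ccccc1 | intermediate
4 | methoxyallene (1-methoxypropa-1,2-diene) | COC=C=C | starting material
5 | 1-lithio-1-methoxyallene | [Li]C(OC)=C=C | intermediate
6 | lithium (2S)-1-(benzoyloxy)-2-[(4S)-2,2-dimethyl-1,3-dioxolan-4-yl]-3-methoxypenta-3,4-dien-2-olate | O=C(OC[C@@]([O-])(C(OC)=C=C)[C@@H]1COC(C)(C)O1)c1ccccc1.[Li+] | intermediate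
7 | (2S)-2-[(4S)-2,2-dimethyl-1,3-dioxolan-4-yl]-3-methoxy-2-(methoxymethoxy)penta-3,4-dien-1-yl benzoate | O=C(OC[C@@](OCOC)(C(OC)=C=C)[C@@H]1COC(C)(C)O1)c1ccccc1 | intermediate
8 | (2S)-2-[(4S)-2,2-dimethyl-1,3-dioxolan-4-yl]-2-(methoxymethoxy)-3-oxopent-4-en-1-yl benzoate | O=C(OC[C@@](OCOC)(C(=O)C=C)[C@@H]1COC(C)(C)O1)c1ccccc1 | intermediate
9 | allyl benzoate | C=CCOC(=O)c1ccccc1 | starting material
10 | (2E,5S)-5-[(4S)-2,2-dimethyl-1,3-dioxolan-4-yl]-5-(methoxymethoxy)-4-oxohex-2-ene-1,6-diyl dibenzoate | O=C(OC[C@@](OCOC)(C(=O)/C=C/COC(=O)c1ccccc1)[C@@H]1COC(C)(C)O1)c1ccccc1 | intermediate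
11 | (2E,5S)-5-formyl-5-(methoxymethoxy)-4-oxohex-2-ene-1,6-diyl dibenzoate | O=C(OC[C@@](OCOC)(C(=O)/C=C/COC(=O)c1ccccc1)C=O)c1ccccc1 | intermediate
12 | bromomagnesium dienolate of 11 (C1 and C4 cis on C5=C6, benzoate E on C3=C4) | O=C(OC[C@@](OCOC)(/C(O[Mg]Br)=C\C=C\OC(=O)c1ccccc1)C=O)c1ccccc1 | intermediate
13 | [(1S,5R,6S)-5-(benzoyloxy)-1-(methoxymethoxy)-2-oxo-6-[(trimethylsilyl)oxy]cyclohex-3-en-1-yl]methyl benzoate | O=C(OC[C@@]1(OCOC)C(=O)C=C[C@@H](OC(=O)c2ccccc2)[C@@H]1O[Si](C)(C)C)c1ccccc1 | intermediate
14 | [(1S,5R,6S)-5-(benzoyloxy)-6-hydroxy-1-(methoxymethoxy)-2-oxocyclohex-3-en-1-yl]methyl benzoate | O=C(OC[C@@]1(OCOC)C(=O)C=C[C@@H](OC(=O)c2ccccc2)[C@@H]1O)c1ccccc1 | intermediate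
15 | zeylenone, [(1S,5R,6S)-5-(benzoyloxy)-1,6-dihydroxy-2-oxocyclohex-3-en-1-yl]methyl benzoate | O=C(OC[C@@]1(O)C(=O)C=C[C@@H](OC(=O)c2ccccc2)[C@@H]1O)c1ccccc1 | target

Total step count: 8
Longest linear sequence: 8 steps, from L-erythrulose 1 to zeylenone 15.

Steps most likely to fail

Step 7 (key ring closure). The dienolate may not reach the one geometry that can cyclise, facial control at C2 may be eroded if the chelate is not formed, or the aldolate may undergo retro-aldol or benzoyl shift before it is silylated.

Step 3 (allene addition in the presence of the benzoate). The organolithium may attack the ester, enolise the α-benzoyloxy ketone, or the tertiary alkoxide may take over the benzoyl group before it is alkylated. The fallback carries the primary oxygen as a silyl ether through the addition. It sets out from 2: TBSCl/imidazole in DMF should give 2-[(tert-butyldimethylsilyl)oxy]-1-[(4S)-2,2-dimethyl-1,3-dioxolan-4-yl]ethan-1-one F1. Lithiated methoxyallene followed by chloromethyl methyl ether, as in step 3, should give tert-butyl{[(2S)-2-[(4S)-2,2-dimethyl-1,3-dioxolan-4-yl]-3-methoxy-2-(methoxymethoxy)penta-3,4-dien-1-yl]oxy}dimethylsilane F2. Bu4NF buffered with AcOH in THF should give (2S)-2-[(4S)-2,2-dimethyl-1,3-dioxolan-4-yl]-3-methoxy-2-(methoxymethoxy)penta-3,4-dien-1-ol F3, and BzCl/pyridine comes back to the route at 7.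

Step 6 (one-flask acetonide hydrolysis and glycol cleavage). In the wet acidic medium the non-enolisable β-keto aldehyde may hydrate and lose its formyl group, and the transient diol may add to the enone in an oxa-Michael fashion. The fallback separates the two events and cleaves the diol under anhydrous, buffered conditions. It sets out from 10: aqueous acetic acid at rt (or CeCl3·7H2O/oxalic acid in MeCN) should give (2E,5S)-5-[(1S)-1,2-dihydroxyethyl]-5-(methoxymethoxy)-4-oxohex-2-ene-1,6-diyl dibenzoate F4, and Pb(OAc)4 over K2CO3 in CH2Cl2 at 0 °C comes back to the route at 11, which would be used at once.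

Further compounds
F1 | step 3 | 2-[(tert-butyldimethylsilyl)oxy]-1-[(4S)-2,2-dimethyl-1,3-dioxolan-4-yl]ethan-1-one | CC(C)(C)[Si](C)(C)OCC(=O)[C@@H]1COC(C)(C)O1
F2 | step 3 | tert-butyl{[(2S)-2-[(4S)-2,2-dimethyl-1,3-dioxolan-4-yl]-3-methoxy-2-(methoxymethoxy)penta-3,4-dien-1-yl]oxy}dimethylsilane | CC(C)(C)[Si](C)(C)OC[C@@](OCOC)(C(OC)=C=C)[C@@H]1COC(C)(C)O1
F3 | step 3 | (2S)-2-[(4S)-2,2-dimethyl-1,3-dioxolan-4-yl]-3-methoxy-2-(methoxymethoxy)penta-3,4-dien-1-ol | OC[C@@](OCOC)(C(OC)=C=C)[C@@H]1COC(C)(C)O1
F4 | step 6 | (2E,5S)-5-[(1S)-1,2-dihydroxyethyl]-5-(methoxymethoxy)-4-oxohex-2-ene-1,6-diyl dibenzoate | O=C(OC[C@@](OCOC)(C(=O)/C=C/COC(=O)c1ccccc1)[C@@H](O)CO)c1ccccc1
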